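Every D that left the free pool went one of two ways: in pairs into E, or singly, on to Q or with L on to Z. That tally held at any moment, so I divided one rate by the other and time dropped out.

| setting | amber | green | eta | zeta | theta | alpha |
|---|---|---|---|---|---|---|
| D | 0.10 M | 0.10 M | 0.10 M (fed, over 1.0 h) | 0.10 M | 0.10 M | 0.10 M |
| L | 0.070 M | 0.035 M | 0.0700 M | 0.0700 M | 0.0700 M (in portions, 4, over 1.0 h) | 0.0700 M (fed, over 1.0 h) |
| remark | run made earlier | run made earlier | all else is in the flask from the start; the feed brings no volume worth counting | everything together at the start | first portion at the start, last at 1.0 h | all else is in the flask from the start; the feed brings no volume worth counting |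
| time |  |  | 80 min | 80 min | 80 min | 80 min |

| run | time / min | J / % | E / % |
|---|---|---|---|
| amber | 10.0 | 0 | 20 |
| amber | 30.0 | 1 | 24 |
| amber | 50.0 | 5 | 22 |
| amber | 80.0 | 7 | 24 |
| green | 0.667 | 0 | 6 |
| green | 1.33 | 0 | 11 |
| green | 3.00 | 0 | 16 |
| green | 8.00 | 0 | 24 |

(readings scatter by 1.5 percentage points)

1. the flask with the highest share of J in J plus E ("all alike" if they lie within 1.5 percentage points) (eta / zeta / theta / alpha / all alike)
2. share of J in J plus E at the end, eta
3. share of J in J plus E at the end, zeta
4. share of J in J plus E at the end, theta
5. share of J in J plus E at the end, alpha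

- percentages count the D that a species holds: one E counts as two
- J is meant together with its G
- solid, in amounts per volume of the solution: G
- what was read earlier has a scatter of 1.5 percentage points, one standard deviation
- steps thought possible: D <-> Q; D + L <-> X + Z; Z + L <-> X + J; 2 D -> E; G <-> J

You wanted a quick number, so here is mine. In amber, E stood at 24 % at 80.0 min, a reading. D fell from its charge towards zero, so I took the midway level as typical. There the split ratio (a selectivity factor), pairs over singles, was E/(1−E). At full charge that made it 0.632. The charge over this ratio gave 0.158 M: the crossover concentration c×, the c(D) at which pairs and singles use D equally. At amber's c(L), the share of passing D that goes to E is then c(D)/(c(D)+c×).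

For the single routes I needed a clock once. Green's first reading gave the pair rate at full charge, 0.0900 min⁻¹. Dividing by the ratio gave a pseudo-first-order constant of 0.142 min⁻¹. Eta's feed against that constant gave me a level of c(D) near 0.0117 M, far below c×. So I reckoned E in eta at 6.88 % of the charge. With your 5 per cent for J, that meant a share of 42.1 % in eta.

Your forecast put eta first at 55 %, with 24 %, 8 % and 6 % for zeta, theta and alpha. Its ground was that “second-order E falls to about 4%”. We parted on that E.

The flasks gave 41.8 % in eta, 22.0 % in zeta, 8.82 % in theta and 7.13 % in alpha, so eta stood highest.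

    D ⇌ Q (K = 17.0, k = 0.00110 s⁻¹)
    D + L ⇌ X + Z (K = 100, k = 0.0270 M⁻¹ s⁻¹)
    Z + L ⇌ X + J (K = 1.30, k = 0.00170 M⁻¹ s⁻¹)
    2 D → E (k = 0.00810 M⁻¹ s⁻¹)
    G ⇌ J, rate k5*(cs5 - [J]) while solid is left; crystals form when [J] > cs5 (solubility = 0.0650 M, k = 0.00640 s⁻¹)

At 60.0 min, when its feed ended, eta held D at 14.4 %; on c× that sends 8.35 % of the D then passing to E, and E stood at 6.64 % at that moment. In zeta, the forward half-life of D was 6.1 min by the L step against 11 min by the Q step. Alpha's mean c(L) over the feed was 0.0264 M, which scales c× to 0.0960 M. The midway rule then gives E 34.3 %, and alpha's E stood at 37.1 %.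

The numbers in the tables were computed with made-up constants, and the scatter is random.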